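**Retrosynthetic overview**
1. Chalcone: the aryl–C(=O) bond is made last-but-one by ortho-lithiation of the MOM-protected A ring and acylation with a p-coumaric Weinreb amide (Heck reaction of protected 4-iodophenol with N-methoxy-N-methylacrylamide).
2. C3 and C4: the C3 carbinol comes from reduction of a pyran-3-one, the C4–H from hydrogenation of a 2,6-trans-2H-pyran-3(6H)-one; the A ring is attached at C4 by Negishi coupling of an α-bromoenone with an arylzinc (A ring from anisole by C–H borylation/oxidation).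
3. Pyran ring (the only ring built; the benzene rings are bought): oxidative furan-to-pyranone ring expansion (Achmatowicz) of an (S)-aryl 3-bromofuryl carbinol, telescoped with trans C6-alkynylation by an aryl(silyl)acetylene.
4. Carbinol (future C2): catalytic asymmetric aryl transfer to 3-bromofurfural; one TBS-protected 4-iodophenol supplies all three p-hydroxyphenyl groups.

Target configuration read from the SMILES: (2S,3S,4S,6S); 2-aryl and 3-OH cis, 4-aryl and 6-phenethyl on the opposite face (2-aryl axial, the other three equatorial).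

Assumption: (−)-MIB delivers the aryl group to the Si face of aldehyde 5, as it does with benzaldehydes; if the opposite sense is found, (+)-MIB is used.

**Route**

Step 1
Reactants: 1 4-iodophenol
Product: 2 tert-butyl(4-iodophenoxy)dimethylsilane
Conditions: TBSCl, imidazole, DMF, rt
Reagents that add atoms: tert-butyldimethylsilyl chloride CC(C)(C)[Si](C)(C)Cl
Why: Imidazole-promoted O-silylation of a phenol; no stereocentre is involved.

Step 2
Reactants: 2 tert-butyl(4-iodophenoxy)dimethylsilane; 3 ethynyltrimethylsilane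
Product: 4 tert-butyldimethyl{4-[(trimethylsilyl)ethynyl]phenoxy}silane
Conditions: PdCl2(PPh3)2 (2 mol %), CuI (4 mol %), Et3N, THF, rt
Reagents that add atoms: none
Why: Sonogashira coupling of an aryl iodide with a terminal alkyne proceeds at room temperature and leaves both silyl groups in place.

Step 3
Reactants: 2 tert-butyl(4-iodophenoxy)dimethylsilane; 5 3-bromofuran-2-carbaldehyde
Product: 8 (S)-(3-bromofuran-2-yl)[4-(tert-butyldimethylsilyloxy)phenyl]methanol, via aryllithium 6 (not isolated), via butyl(aryl)zinc 7 (not isolated)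
Conditions: 2 (1.6 equiv), n-BuLi, t-BuOMe, −78 °C; ZnCl2, then n-BuLi; TEEDA; (−)-MIB (5 mol %), 5, toluene, 0 °C; aq NH4Cl
Reagents that add atoms: none
Why: Catalytic asymmetric aryl transfer from a mixed aryl(alkyl)zinc to an aldehyde (Walsh-type amino-alcohol catalysis): the MIB–zinc complex delivers the aryl group to the Si face of 5 and sets the (S)-carbinol centre that becomes C2, while TEEDA binds LiCl and suppresses the racemic background addition.

Step 4
Reactants: 8 (S)-(3-bromofuran-2-yl)[4-(tert-butyldimethylsilyloxy)phenyl]methanol; 4 tert-butyldimethyl{4-[(trimethylsilyl)ethynyl]phenoxy}silane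
Product: 10 (2S,6R)-4-bromo-2-[4-(tert-butyldimethylsilyloxy)phenyl]-6-{[4-(tert-butyldimethylsilyloxy)phenyl]ethynyl}-2H-pyran-3(6H)-one (2,6-trans), via lactol 9 (not isolated)
Conditions: mCPBA (1.0 equiv), CH2Cl2, 0 °C; then 4 (1.5 equiv), 4 Å MS, TMSOTf (0.3 equiv), −78 → −30 °C
Reagents that add atoms: meta-chloroperoxybenzoic acid OOC(=O)c1cccc(Cl)c1
Why: Proposed new method: mCPBA turns the furyl carbinol into the 6-hydroxy-2H-pyran-3(6H)-one (Achmatowicz oxidative ring expansion; the carbinol oxygen becomes the ring oxygen and C2 is untouched), and in the same flask catalytic TMSOTf ionises the unactivated hemiacetal to a 3-oxo-2H-pyrylium (oxocarbenium) ion that the aryl(silyl)acetylene attacks through its silicon-bearing carbon (β-silyl, α-aryl vinyl cation, then loss of the silyl group) on the face anti to the C2 aryl group, which forms the C6–C bond and sets C6 trans to C2; the closest known reactions are the Achmatowicz rearrangement followed by Kishi-type Lewis-acid C-glycosylation of isolated anomeric acetates with allylsilanes, and Isobe's C-alkynylation of glycal acetates with silylacetylenes.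

Step 5
Reactants: 11 anisole
Product: 13 5-methoxybenzene-1,3-diol, via diboronate 12 (not isolated)
Conditions: B2pin2 (1.2 equiv), [Ir(OMe)(cod)]2 (1.5 mol %), dtbpy (3 mol %), THF, 60 °C; then aq NaOH, H2O2, 0 °C → rt; acidify
Reagents that add atoms: hydrogen peroxide OO
Why: Sterically controlled Ir-catalysed C–H borylation puts both boryl groups meta to OMe (after the first meta-borylation only C5 has no ortho substituent) and one-pot oxidation of the C–B bonds gives the 1,3,5-trioxygenated ring; the para-borylated by-product ends as 4-methoxyphenol and is separated, which limits the yield to about 60%.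

Step 6
Reactants: 13 5-methoxybenzene-1,3-diol
Product: 14 1-methoxy-3,5-bis(methoxymethoxy)benzene
Conditions: MOMCl (2.5 equiv), i-Pr2NEt, CH2Cl2, 0 °C → rt
Reagents that add atoms: chloromethyl methyl ether COCCl
Why: Williamson-type O-alkylation of both phenols installs the MOM groups that later direct both lithiations.

Step 7
Reactants: 14 1-methoxy-3,5-bis(methoxymethoxy)benzene; 10 (2S,6R)-4-bromo-2-[4-(tert-butyldimethylsilyloxy)phenyl]-6-{[4-(tert-butyldimethylsilyloxy)phenyl]ethynyl}-2H-pyran-3(6H)-one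
Product: 17 (2S,6R)-2-[4-(tert-butyldimethylsilyloxy)phenyl]-6-{[4-(tert-butyldimethylsilyloxy)phenyl]ethynyl}-4-[4-methoxy-2,6-bis(methoxymethoxy)phenyl]-2H-pyran-3(6H)-one, via aryllithium 15 (not isolated), via arylzinc chloride 16 (not isolated)
Conditions: 14 (1.3 equiv), n-BuLi, THF, 0 °C; ZnCl2, 0 °C → rt; then 10, Pd2(dba)3 (2.5 mol %), SPhos (10 mol %), THF, 40 °C
Reagents that add atoms: none
Why: Directed ortho-metalation takes place at the carbon flanked by the two OMOM groups, transmetalation gives a non-basic arylzinc, and Negishi coupling with the α-bromoenone forms the C4–aryl bond without touching the ketone, the alkyne or the acidic C2–H.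

Step 8
Reactants: 17 (2S,6R)-2-[4-(tert-butyldimethylsilyloxy)phenyl]-6-{[4-(tert-butyldimethylsilyloxy)phenyl]ethynyl}-4-[4-methoxy-2,6-bis(methoxymethoxy)phenyl]-2H-pyran-3(6H)-one
Product: 18 (2S,4S,6S)-2-[4-(tert-butyldimethylsilyloxy)phenyl]-6-{2-[4-(tert-butyldimethylsilyloxy)phenyl]ethyl}-4-[4-methoxy-2,6-bis(methoxymethoxy)phenyl]dihydro-2H-pyran-3(4H)-one
Conditions: H2 (1–3 atm), 10% Pd/C, EtOAc, rt, stopped after 3 equiv H2
Reagents that add atoms: none
Why: Heterogeneous catalytic hydrogenation saturates the alkyne and then adds H2 syn to the C4=C5 enone bond from the face opposite the adjacent C6 side chain, which places the C4 aryl group cis to the C6 chain (4S); the ketone and the silyl and MOM ethers are inert, and the aprotic solvent disfavours benzylic C–O hydrogenolysis.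

Step 9
Reactants: 18 (2S,4S,6S)-2-[4-(tert-butyldimethylsilyloxy)phenyl]-6-{2-[4-(tert-butyldimethylsilyloxy)phenyl]ethyl}-4-[4-methoxy-2,6-bis(methoxymethoxy)phenyl]dihydro-2H-pyran-3(4H)-one
Product: 19 (2S,3S,4S,6S)-2-[4-(tert-butyldimethylsilyloxy)phenyl]-6-{2-[4-(tert-butyldimethylsilyloxy)phenyl]ethyl}-4-[4-methoxy-2,6-bis(methoxymethoxy)phenyl]tetrahydro-2H-pyran-3-ol
Conditions: NaBH4, CeCl3·7H2O, MeOH/THF, −40 °C
Reagents that add atoms: none
Why: In the chair anchored by the equatorial C4-aryl and C6-alkyl groups the C2-aryl group is axial and blocks its own face, so hydride (Luche-type borohydride reduction, weakly basic) attacks axially from the other face and gives the equatorial 3-OH, cis to the C2 aryl and trans to the C4 aryl (3S).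

Step 10
Reactants: 2 tert-butyl(4-iodophenoxy)dimethylsilane; 20 N-methoxy-N-methylacrylamide
Product: 21 (E)-3-[4-(tert-butyldimethylsilyloxy)phenyl]-N-methoxy-N-methylprop-2-enamide
Conditions: Pd(OAc)2 (3 mol %), P(o-tol)3 (6 mol %), Et3N, MeCN, 80 °C
Reagents that add atoms: none
Why: Mizoroki–Heck reaction of an aryl iodide with an acrylamide gives the (E)-alkene through syn-insertion and syn-β-hydride elimination.

Step 11
Reactants: 19 (2S,3S,4S,6S)-2-[4-(tert-butyldimethylsilyloxy)phenyl]-6-{2-[4-(tert-butyldimethylsilyloxy)phenyl]ethyl}-4-[4-methoxy-2,6-bis(methoxymethoxy)phenyl]tetrahydro-2H-pyran-3-ol; 21 (E)-3-[4-(tert-butyldimethylsilyloxy)phenyl]-N-methoxy-N-methylprop-2-enamide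
Product: 23 (E)-1-{3-[(2S,3S,4S,6S)-2-[4-(tert-butyldimethylsilyloxy)phenyl]-6-{2-[4-(tert-butyldimethylsilyloxy)phenyl]ethyl}-3-hydroxytetrahydro-2H-pyran-4-yl]-6-methoxy-2,4-bis(methoxymethoxy)phenyl}-3-[4-(tert-butyldimethylsilyloxy)phenyl]prop-2-en-1-one, via dilithio species 22 (not isolated)
Conditions: n-BuLi (2.3 equiv), TMEDA, THF, −20 → 0 °C; then 21 (1.3 equiv), −78 → 0 °C; aq NH4Cl
Reagents that add atoms: none
Why: After deprotonation of the 3-OH, directed ortho-metalation occurs at the only ring C–H left on the A ring (two equivalent sites flanked by OMe and OMOM), and the aryllithium adds 1,2 to the Weinreb amide, whose stable chelate prevents over-addition and leaves the (E)-alkene intact.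

Step 12
Reactants: 23 the protected chalcone from step 11
Product: 24 target, (E)-1-{2,4-dihydroxy-3-[(2S,3S,4S,6S)-3-hydroxy-2-(4-hydroxyphenyl)-6-[2-(4-hydroxyphenyl)ethyl]tetrahydro-2H-pyran-4-yl]-6-methoxyphenyl}-3-(4-hydroxyphenyl)prop-2-en-1-one
Conditions: 3 M aq HCl, MeOH/THF, 40 °C, stopped at full conversion
Reagents that add atoms: none
Why: Acid-catalysed acetal exchange removes both MOM groups and methanolysis cleaves the three aryl silyl ethers, while under these mild conditions the 2'-hydroxychalcone and the pyran stereocentres are expected to stay unchanged.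

**Compound list**
1 | 4-iodophenol | Oc1ccc(I)cc1 | starting material
2 | tert-butyl(4-iodophenoxy)dimethylsilane | CC(C)(C)[Si](C)(C)Oc1ccc(I)cc1 | intermediate
3 | ethynyltrimethylsilane | C#C[Si](C)(C)C | starting material
4 | tert-butyldimethyl{4-[(trimethylsilyl)ethynyl]phenoxy}silane | C[Si](C)(C)C#Cc1ccc(O[Si](C)(C)C(C)(C)C)cc1 | intermediate
5 | 3-bromofuran-2-carbaldehyde | O=Cc1occc1Br | starting material
6 | [4-(tert-butyldimethylsilyloxy)phenyl]lithium | [Li]c1ccc(O[Si](C)(C)C(C)(C)C)cc1 | intermediate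
7 | butyl[4-(tert-butyldimethylsilyloxy)phenyl]zinc | CCCC[Zn]c1ccc(O[Si](C)(C)C(C)(C)C)cc1 | intermediate
8 | (S)-(3-bromofuran-2-yl)[4-(tert-butyldimethylsilyloxy)phenyl]methanol | O[C@H](c1occc1Br)c1ccc(O[Si](C)(C)C(C)(C)C)cc1 | intermediate
9 | (2S)-4-bromo-2-[4-(tert-butyldimethylsilyloxy)phenyl]-6-hydroxy-2H-pyran-3(6H)-one (anomer mixture) | OC1C=C(Br)C(=O)[C@H](c2ccc(O[Si](C)(C)C(C)(C)C)cc2)O1 | intermediate
10 | (2S,6R)-4-bromo-2-[4-(tert-butyldimethylsilyloxy)phenyl]-6-{[4-(tert-butyldimethylsilyloxy)phenyl]ethynyl}-2H-pyran-3(6H)-one | O=C1C(Br)=C[C@H](C#Cc2ccc(O[Si](C)(C)C(C)(C)C)cc2)O[C@H]1c1ccc(O[Si](C)(C)C(C)(C)C)cc1 | intermediate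
11 | anisole | COc1ccccc1 | starting material
12 | 2,2'-(5-methoxy-1,3-phenylene)bis(4,4,5,5-tetramethyl-1,3,2-dioxaborolane) | COc1cc(B2OC(C)(C)C(C)(C)O2)cc(B2OC(C)(C)C(C)(C)O2)c1 | intermediate
13 | 5-methoxybenzene-1,3-diol | COc1cc(O)cc(O)c1 | intermediate
14 | 1-methoxy-3,5-bis(methoxymethoxy)benzene | COCOc1cc(OC)cc(OCOC)c1 | intermediate
15 | [4-methoxy-2,6-bis(methoxymethoxy)phenyl]lithium | [Li]c1c(OCOC)cc(OC)cc1OCOC | intermediate
16 | chloro[4-methoxy-2,6-bis(methoxymethoxy)phenyl]zinc | Cl[Zn]c1c(OCOC)cc(OC)cc1OCOC | intermediate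
17 | (2S,6R)-2-[4-(tert-butyldimethylsilyloxy)phenyl]-6-{[4-(tert-butyldimethylsilyloxy)phenyl]ethynyl}-4-[4-methoxy-2,6-bis(methoxymethoxy)phenyl]-2H-pyran-3(6H)-one | O=C1C(c2c(OCOC)cc(OC)cc2OCOC)=C[C@H](C#Cc2ccc(O[Si](C)(C)C(C)(C)C)cc2)O[C@H]1c1ccc(O[Si](C)(C)C(C)(C)C)cc1 | intermediate
18 | (2S,4S,6S)-2-[4-(tert-butyldimethylsilyloxy)phenyl]-6-{2-[4-(tert-butyldimethylsilyloxy)phenyl]ethyl}-4-[4-methoxy-2,6-bis(methoxymethoxy)phenyl]dihydro-2H-pyran-3(4H)-one | O=C1[C@H](c2c(OCOC)cc(OC)cc2OCOC)C[C@H](CCc2ccc(O[Si](C)(C)C(C)(C)C)cc2)O[C@H]1c1ccc(O[Si](C)(C)C(C)(C)C)cc1 | intermediate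
19 | (2S,3S,4S,6S)-2-[4-(tert-butyldimethylsilyloxy)phenyl]-6-{2-[4-(tert-butyldimethylsilyloxy)phenyl]ethyl}-4-[4-methoxy-2,6-bis(methoxymethoxy)phenyl]tetrahydro-2H-pyran-3-ol | COc1cc(OCOC)c([C@@H]2C[C@H](CCc3ccc(O[Si](C)(C)C(C)(C)C)cc3)O[C@@H](c3ccc(O[Si](C)(C)C(C)(C)C)cc3)[C@H]2O)c(OCOC)c1 | intermediate
20 | N-methoxy-N-methylacrylamide | C=CC(=O)N(C)OC | starting material
21 | (E)-3-[4-(tert-butyldimethylsilyloxy)phenyl]-N-methoxy-N-methylprop-2-enamide | CON(C)C(=O)/C=C/c1ccc(O[Si](C)(C)C(C)(C)C)cc1 | intermediate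
22 | dilithio species of 19 (lithium 3-alkoxide, aryllithium between OMe and OMOM) | COc1cc(OCOC)c([C@@H]2C[C@H](CCc3ccc(O[Si](C)(C)C(C)(C)C)cc3)O[C@@H](c3ccc(O[Si](C)(C)C(C)(C)C)cc3)[C@H]2O[Li])c(OCOC)c1[Li] | intermediate
23 | protected chalcone (two MOM, three TBS) | COc1cc(OCOC)c([C@@H]2C[C@H](CCc3ccc(O[Si](C)(C)C(C)(C)C)cc3)O[C@@H](c3ccc(O[Si](C)(C)C(C)(C)C)cc3)[C@H]2O)c(OCOC)c1C(=O)/C=C/c1ccc(O[Si](C)(C)C(C)(C)C)cc1 | intermediate
24 | CNP0310862.1 | COc1cc(O)c([C@@H]2C[C@H](CCc3ccc(O)cc3)O[C@@H](c3ccc(O)cc3)[C@H]2O)c(O)c1C(=O)/C=C/c1ccc(O)cc1 | target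

**Totals**
Total step count: 12. Longest linear sequence: 8 steps (steps 1, 3, 4, 7, 8, 9, 11, 12, from 4-iodophenol).

**Three steps most likely to fail**

Step 4 (the proposed new step). The free hemiacetal may ionise sluggishly, or the 2-aryl oxocarbenium ion may lose the C2 proton to an aromatic 3-hydroxypyrylium and so lose the C2 configuration. The fallback uses known chemistry, sets out from 8 and returns at 10. The mCPBA Achmatowicz rearrangement is run alone and lactol 9 is isolated. Acetylation (Ac2O, pyridine, DMAP) gives the anomeric acetate (2S)-4-bromo-2-[4-(tert-butyldimethylsilyloxy)phenyl]-3-oxo-3,6-dihydro-2H-pyran-6-yl acetate F1. F1 is then treated with alkynylsilane 4 and SnCl4 or BF3·OEt2 in CH2Cl2 at −40 °C, the established Lewis-acid C-glycosylation of an isolated acetate donor, to give 10.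

Step 8. The two flanking substituents at C2 and C6 lie on opposite faces, so the facial selectivity at C4 is not certain; benzylic or allylic C–O hydrogenolysis is also possible. The fallback sets out from 17 and returns at 19, replacing steric control by hydroxyl direction. Reagent-controlled 1,2-reduction with (S)-Me-CBS and catecholborane (enone arm as the large group) gives the cis-2,3 allylic alcohol (2S,3S,6R)-3,6-dihydro-2H-pyran-3-ol F2. Hydrogenation over Pd/C(en) saturates only the alkyne and gives the alkyne-saturated allylic alcohol F3. Crabtree's catalyst under H2 in CH2Cl2 then delivers hydrogen to C4 from the face of the 3-OH and gives 19 directly.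

Step 11. Lithiation of a late intermediate may compete with deprotonation at the benzylic C2–H next to the ring oxygen (Wittig-type rearrangement) or with silyl migration on the aryl TBS ethers. The fallback sets out from 19 and returns at 23, replacing deprotonation by halogenation and halogen–metal exchange. NIS in MeCN at 0 °C iodinates the only free A-ring position and gives aryl iodide F4. i-PrMgCl·LiCl (2.2 equiv, THF, −20 → 0 °C) deprotonates the alcohol and exchanges iodine for magnesium to give the bis-magnesium species F5, which is acylated with Weinreb amide 21 to give 23.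

**Further compounds**
F1 | step 4 | (2S)-4-bromo-2-[4-(tert-butyldimethylsilyloxy)phenyl]-3-oxo-3,6-dihydro-2H-pyran-6-yl acetate | CC(=O)OC1C=C(Br)C(=O)[C@H](c2ccc(O[Si](C)(C)C(C)(C)C)cc2)O1
F2 | step 8 | (2S,3S,6R)-2-[4-(tert-butyldimethylsilyloxy)phenyl]-6-{[4-(tert-butyldimethylsilyloxy)phenyl]ethynyl}-4-[4-methoxy-2,6-bis(methoxymethoxy)phenyl]-3,6-dihydro-2H-pyran-3-ol | O[C@H]1C(c2c(OCOC)cc(OC)cc2OCOC)=C[C@H](C#Cc2ccc(O[Si](C)(C)C(C)(C)C)cc2)O[C@H]1c1ccc(O[Si](C)(C)C(C)(C)C)cc1
F3 | step 8 | (2S,3S,6S)-2-[4-(tert-butyldimethylsilyloxy)phenyl]-6-{2-[4-(tert-butyldimethylsilyloxy)phenyl]ethyl}-4-[4-methoxy-2,6-bis(methoxymethoxy)phenyl]-3,6-dihydro-2H-pyran-3-ol | O[C@H]1C(c2c(OCOC)cc(OC)cc2OCOC)=C[C@H](CCc2ccc(O[Si](C)(C)C(C)(C)C)cc2)O[C@H]1c1ccc(O[Si](C)(C)C(C)(C)C)cc1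
F4 | step 11 | (2S,3S,4S,6S)-2-[4-(tert-butyldimethylsilyloxy)phenyl]-6-{2-[4-(tert-butyldimethylsilyloxy)phenyl]ethyl}-4-[3-iodo-4-methoxy-2,6-bis(methoxymethoxy)phenyl]tetrahydro-2H-pyran-3-ol | COc1cc(OCOC)c([C@@H]2C[C@H](CCc3ccc(O[Si](C)(C)C(C)(C)C)cc3)O[C@@H](c3ccc(O[Si](C)(C)C(C)(C)C)cc3)[C@H]2O)c(OCOC)c1I
F5 | step 11 | bis-magnesium species of F4 (chloromagnesium 3-alkoxide, arylmagnesium chloride) | COc1cc(OCOC)c([C@@H]2C[C@H](CCc3ccc(O[Si](C)(C)C(C)(C)C)cc3)O[C@@H](c3ccc(O[Si](C)(C)C(C)(C)C)cc3)[C@H]2O[Mg]Cl)c(OCOC)c1[Mg]Cl
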